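**Retrosynthetic overview**
- The target comes from its 15‑O‑acetate by lipase deacetylation. The 6β‑isovalerate and 7α‑acetate are set on a 6‑oxo‑labd‑8‑ene by dienolate hydroxylation at C7, α‑face hydride delivery to C6 and acylation.
- The 6‑ketone comes from a 6‑nitro trans‑decalin (Nef), which comes from an acyclic (E)‑nitro triene by intramolecular Diels–Alder reaction. Rings A and B form together here (C5–C10 and C6–C7 bonds); no ring exists before this step.
- The nitro triene comes from a γ‑lactol (Henry, then acetylation/elimination), itself from a nitrile (i‑Bu2AlH). The 2‑substituted diene comes from a Weinreb amide (MeMgBr, then Wittig).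
- The (E)‑tetrasubstituted C9=C10 alkene comes from an ynamide by anti‑dibromination and two stereoretentive Pd couplings (methyl at C10, B‑alkyl Suzuki of the C11–C15 chain at C9).
- The ynamide comes from (S)‑epichlorohydrin, isobutyronitrile and N‑methoxy‑N‑methylpropiolamide; the chain comes from (E)‑3‑methylpent‑2‑en‑4‑yn‑1‑ol.

Assumption: the SMILES is read as the normal labdane (2S,5S,6S,7S,10S,13E), i.e. 2α‑OAc, 6β‑O‑isovaleryl, 7α‑OAc, 5α‑H, 10β‑CH3; labdane numbering (C1–C20) is used for locants.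
Assumption: conjugate bases made by simple deprotonation (lithiated nitrile, lithium acetylide, nitronate, enolate) count as the reacting form of the numbered compound and get no number of their own.

**Route**

Step 1
Reactants: 1 isobutyronitrile; 2 (S)-epichlorohydrin
Product: 4 2,2-dimethyl-3-[(2S)-oxiran-2-yl]propanenitrile, via chlorohydrin alkoxide 3 (not isolated)
Conditions: LiN(i-Pr)2, THF, −78 °C; then 2 (1.5 equiv), −78 °C → rt
Reagents that add atoms: none
Why: Alkylation of a nitrile anion: SN2 opening of the epoxide CH2 followed by 3‑exo‑tet closure of the chlorohydrin alkoxide; the stereocentre of 2 is never a reaction site and becomes C2 of the target.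

Step 2
Reactants: 4 2,2-dimethyl-3-[(2S)-oxiran-2-yl]propanenitrile; 5 N-methoxy-N-methylprop-2-ynamide
Product: 6 (5R)-7-cyano-5-hydroxy-N-methoxy-N,7-dimethyloct-2-ynamide
Conditions: 5, n-BuLi, THF, −78 °C; BF3·OEt2; then 4, −78 °C
Reagents that add atoms: none
Why: BF3‑promoted alkynylation of an epoxide (Yamaguchi‑type): the lithium acetylide attacks the unsubstituted epoxide carbon only, so the carbinol centre is untouched.

Step 3
Reactants: 6 (5R)-7-cyano-5-hydroxy-N-methoxy-N,7-dimethyloct-2-ynamide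
Product: 7 (2E,5S)-2,3-dibromo-7-cyano-5-hydroxy-N-methoxy-N,7-dimethyloct-2-enamide
Conditions: Br2 (1.05 equiv), CH2Cl2, −20 → 0 °C, dark
Reagents that add atoms: bromine, BrBr
Why: Electrophilic anti‑addition of bromine to the alkyne gives the (E)‑dibromide, placing the C1 methylene trans to the amide carbon (future C8).

Step 4
Reactants: 7 (2E,5S)-2,3-dibromo-7-cyano-5-hydroxy-N-methoxy-N,7-dimethyloct-2-enamide
Product: 8 (2Z,5S)-2-bromo-7-cyano-5-hydroxy-N-methoxy-N,3,7-trimethyloct-2-enamide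
Conditions: MeZnCl (1.3 equiv), Pd(PPh3)4 (5 mol %), THF, 0 °C → rt
Reagents that add atoms: methylzinc chloride, C[Zn]Cl
Why: Negishi coupling: zerovalent palladium inserts first into the β C–Br bond (vinylogous acyl bromide) and couples with retention, so the new methyl (C20) is cis to the amide carbon.

Step 5
Reactants: 9 (2E)-3-methylpent-2-en-4-yn-1-ol
Product: 10 (2E)-3-methylpenta-2,4-dien-1-ol
Conditions: H2 (1 atm), Pd/CaCO3/Pb(OAc)2 (Lindlar catalyst), quinoline, EtOAc, rt
Reagents that add atoms: none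
Why: Lindlar semi‑hydrogenation of the terminal alkyne to a vinyl group; the (E)‑trisubstituted alkene is not touched.

Step 6
Reactants: 10 (2E)-3-methylpenta-2,4-dien-1-ol; 8 (2Z,5S)-2-bromo-7-cyano-5-hydroxy-N-methoxy-N,3,7-trimethyloct-2-enamide
Product: 12 (2E,5R)-7-cyano-5-hydroxy-2-[(3E)-5-hydroxy-3-methylpent-3-en-1-yl]-N-methoxy-N,3,7-trimethyloct-2-enamide, via bis-boryl adduct 11 (not isolated)
Conditions: 10, 9-BBN-H (2.2 equiv), THF, 0 °C → rt; then 8, PdCl2(dppf) (5 mol %), AsPh3, Cs2CO3, DMF/H2O, rt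
Reagents that add atoms: none
Why: Anti‑Markovnikov hydroboration of the vinyl group, then B‑alkyl Suzuki–Miyaura coupling at the α‑bromo enamide with retention, so C11 is cis to C1 and the tetrasubstituted alkene is (E).

Step 7
Reactants: 12 (2E,5R)-7-cyano-5-hydroxy-2-[(3E)-5-hydroxy-3-methylpent-3-en-1-yl]-N-methoxy-N,3,7-trimethyloct-2-enamide
Product: 13 (4R,6E)-4-hydroxy-7-[(3E)-5-hydroxy-3-methylpent-3-en-1-yl]-2,2,6-trimethyl-8-oxonon-6-enenitrile
Conditions: MeMgBr (4 equiv), THF, −20 → 0 °C; aq. NH4Cl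
Reagents that add atoms: methylmagnesium bromide, C[Mg]Br
Why: Weinreb ketone synthesis: the chelated tetrahedral adduct stops at the ketone, and the hindered tertiary nitrile does not react with the Grignard reagent at this temperature.

Step 8
Reactants: 13 (4R,6E)-4-hydroxy-7-[(3E)-5-hydroxy-3-methylpent-3-en-1-yl]-2,2,6-trimethyl-8-oxonon-6-enenitrile
Product: 14 (4R,6E)-4-hydroxy-7-[(3E)-5-hydroxy-3-methylpent-3-en-1-yl]-2,2,6,8-tetramethylnona-6,8-dienenitrile
Conditions: Ph3PCH3Br, KOt-Bu (4 equiv each), THF, 0 °C → rt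
Reagents that add atoms: methyltriphenylphosphonium bromide, C[P+](c1ccccc1)(c1ccccc1)c1ccccc1.[Br-]
Why: Wittig methylenation turns the acetyl group into the isopropenyl group (C8, C7, C17) and completes the diene; no stereocentre is made, and the twisted enone has weakly acidic γ‑hydrogens, so the alkene geometry holds.

Step 9
Reactants: 14 (4R,6E)-4-hydroxy-7-[(3E)-5-hydroxy-3-methylpent-3-en-1-yl]-2,2,6,8-tetramethylnona-6,8-dienenitrile
Product: 17 (5R)-5-{(2E)-3-[(3E)-5-hydroxy-3-methylpent-3-en-1-yl]-2,4-dimethylpenta-2,4-dien-1-yl}-3,3-dimethyloxolan-2-ol (anomer mixture), via N-aluminated aldimine 15 (not isolated), via hydroxy aldehyde 16 (not isolated)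
Conditions: i-Bu2AlH (4.5 equiv), CH2Cl2, −78 °C; then aq. potassium sodium tartrate, SiO2, rt
Reagents that add atoms: water, O
Why: Partial reduction of the nitrile with i‑Bu2AlH to the aldimine and hydrolysis to the aldehyde, which the C2 hydroxyl traps as the five‑membered lactol.

Step 10
Reactants: 17 lactol (name as in step 9)
Product: 20 (1E,5S,7E)-8-[(3E)-5-acetoxy-3-methylpent-3-en-1-yl]-3,3,7,9-tetramethyl-1-nitrodeca-1,7,9-trien-5-yl acetate, via nitro triol 18 (not isolated), via nitro triacetate 19 (not isolated)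
Conditions: CH3NO2 (10 equiv), DBU (0.3 equiv), THF, rt; then Ac2O, Et3N, DMAP (cat.), CH2Cl2, 0 °C → rt
Reagents that add atoms: nitromethane, C[N+](=O)[O-]; acetic anhydride, CC(=O)OC(C)=O
Why: Henry (nitroaldol) reaction on the ring‑opened lactol, then acetylation and E1cB loss of acetic acid give the (E)‑nitroalkene; the unhindered C2 and C15 hydroxyls are acetylated before the neopentyl one, so no free hydroxyl can add to the nitroalkene.

Step 11
Reactants: 20 nitro triene (name as in step 10)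
Product: 21 6α-nitrolabda-8,13E-diene-2α,15-diyl diacetate (trans-decalin: 5α-H and 10β-CH3)
Conditions: toluene (0.01 M), BHT, 110 °C, sealed tube, 36 h
Reagents that add atoms: none
Why: Intramolecular Diels–Alder reaction of an (E)‑nitroalkene: the four‑atom tether folds as a chair with the C2 acetate equatorial (an axial acetate would clash with the axial methyls on C4 and C10) and the nitro group endo, so C5–C10 and C6–C7 form on one face and give the trans‑fused decalin with 10β‑CH3, 5α‑H and 6α‑NO2.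

Step 12
Reactants: 21 6α-nitrolabda-8,13E-diene-2α,15-diyl diacetate
Product: 22 6-oxolabda-8,13E-diene-2α,15-diyl diacetate
Conditions: DBU, MeCN, rt → 40 °C; then TiCl3 (aq.), NH4OAc buffer (pH ≈ 5), THF/H2O, 0 °C → rt
Reagents that add atoms: water, O
Why: Reductive Nef reaction (McMurry conditions): the nitronate is reduced by TiCl3 to the imine, which hydrolyses under buffered conditions to the β,γ‑unsaturated ketone; the trans ring fusion at C5 is also the thermodynamic one.

Step 13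
Reactants: 22 6-oxolabda-8,13E-diene-2α,15-diyl diacetate
Product: 24 6-oxolabda-8,13E-diene-2α,7α,15-triyl triacetate, via 7α-hydroxy ketone alkoxide 23 (not isolated)
Conditions: KN(SiMe3)2 (1.1 equiv), THF, −78 °C; 2-(phenylsulfonyl)-3-phenyloxaziridine (1.3 equiv); then Ac2O, DMAP, −78 → 0 °C
Reagents that add atoms: 2-(phenylsulfonyl)-3-phenyloxaziridine, O=S(=O)(N1OC1c1ccccc1)c1ccccc1; acetic anhydride, CC(=O)OC(C)=O
Why: Davis α‑hydroxylation of the extended enolate formed at the doubly activated C7; the oxidant attacks C7 anti to the axial C10 methyl (α face) to give the 7α‑oxygen, and acetylation in the same flask blocks α‑ketol isomerisation.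

Step 14
Reactants: 24 6-oxolabda-8,13E-diene-2α,7α,15-triyl triacetate
Product: 25 6β-hydroxylabda-8,13E-diene-2α,7α,15-triyl triacetate
Conditions: NaBH4, CeCl3·7H2O, MeOH/THF, −78 → −40 °C
Reagents that add atoms: none
Why: Luche‑type ketone reduction under steric approach control: the β face of C6 is blocked by the syn‑axial methyls on C4 and C10, so hydride enters from the α face and gives the axial 6β‑alcohol.

Step 15
Reactants: 25 6β-hydroxylabda-8,13E-diene-2α,7α,15-triyl triacetate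
Product: 26 6β-(3-methylbutanoyloxy)labda-8,13E-diene-2α,7α,15-triyl triacetate
Conditions: (i-BuCO)2O (4 equiv), DMAP (2 equiv), Et3N, CH2Cl2, 40 °C
Reagents that add atoms: 3-methylbutanoic anhydride, CC(C)CC(=O)OC(=O)CC(C)C
Why: DMAP‑catalysed acyl transfer to the only free hydroxyl; configuration at C6 is retained because the C–O bond is not broken.

Step 16
Reactants: 26 6β-(3-methylbutanoyloxy)labda-8,13E-diene-2α,7α,15-triyl triacetate
Product: 27 15-hydroxy-6β-(3-methylbutanoyloxy)labda-8,13E-diene-2α,7α-diyl diacetate (CNP0257091.1)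
Conditions: Candida antarctica lipase B (immobilised), n-BuOH (5 equiv), t-BuOMe, 30 °C
Reagents that add atoms: none
Why: Lipase‑catalysed transesterification, selective for the unhindered primary allylic acetate; the secondary ring esters on the decalin are expected to be left alone by the enzyme.

**Compound list**
1 | 2-methylpropanenitrile (isobutyronitrile) | CC(C)C#N | starting material
2 | (S)-epichlorohydrin, (2S)-2-(chloromethyl)oxirane | ClC[C@@H]1CO1 | starting material
3 | (4S)-5-chloro-4-hydroxy-2,2-dimethylpentanenitrile (as lithium alkoxide in the flask) | N#CC(C)(C)C[C@H](O)CCl | intermediate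
4 | 2,2-dimethyl-3-[(2S)-oxiran-2-yl]propanenitrile | N#CC(C)(C)C[C@H]1CO1 | intermediate
5 | N-methoxy-N-methylprop-2-ynamide | C#CC(=O)N(C)OC | starting material
6 | (5R)-7-cyano-5-hydroxy-N-methoxy-N,7-dimethyloct-2-ynamide | N#CC(C)(C)C[C@H](O)CC#CC(=O)N(C)OC | intermediate
7 | (2E,5S)-2,3-dibromo-7-cyano-5-hydroxy-N-methoxy-N,7-dimethyloct-2-enamide | N#CC(C)(C)C[C@H](O)C/C(Br)=C(\Br)C(=O)N(C)OC | intermediate
8 | (2Z,5S)-2-bromo-7-cyano-5-hydroxy-N-methoxy-N,3,7-trimethyloct-2-enamide | N#CC(C)(C)C[C@H](O)C/C(C)=C(\Br)C(=O)N(C)OC | intermediate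
9 | (2E)-3-methylpent-2-en-4-yn-1-ol | C#C/C(C)=C/CO | starting material
10 | (2E)-3-methylpenta-2,4-dien-1-ol | C=C/C(C)=C/CO | intermediate
11 | 9-[(3E)-3-methyl-5-(9-borabicyclo[3.3.1]nonan-9-yloxy)pent-3-en-1-yl]-9-borabicyclo[3.3.1]nonane | C(OB1C2CCCC1CCC2)/C=C(\C)CCB1C2CCCC1CCC2 | intermediate
12 | (2E,5R)-7-cyano-5-hydroxy-2-[(3E)-5-hydroxy-3-methylpent-3-en-1-yl]-N-methoxy-N,3,7-trimethyloct-2-enamide | N#CC(C)(C)C[C@H](O)C/C(C)=C(\CC/C(C)=C/CO)C(=O)N(C)OC | intermediate
13 | (4R,6E)-4-hydroxy-7-[(3E)-5-hydroxy-3-methylpent-3-en-1-yl]-2,2,6-trimethyl-8-oxonon-6-enenitrile | N#CC(C)(C)C[C@H](O)C/C(C)=C(\CC/C(C)=C/CO)C(C)=O | intermediate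
14 | (4R,6E)-4-hydroxy-7-[(3E)-5-hydroxy-3-methylpent-3-en-1-yl]-2,2,6,8-tetramethylnona-6,8-dienenitrile | N#CC(C)(C)C[C@H](O)C/C(C)=C(\CC/C(C)=C/CO)C(C)=C | intermediate
15 | (4R,6E)-4-hydroxy-7-[(3E)-5-hydroxy-3-methylpent-3-en-1-yl]-2,2,6,8-tetramethylnona-6,8-dien-1-imine (N-aluminated in the flask) | N=CC(C)(C)C[C@H](O)C/C(C)=C(\CC/C(C)=C/CO)C(C)=C | intermediate
16 | (4R,6E)-4-hydroxy-7-[(3E)-5-hydroxy-3-methylpent-3-en-1-yl]-2,2,6,8-tetramethylnona-6,8-dienal | O=CC(C)(C)C[C@H](O)C/C(C)=C(\CC/C(C)=C/CO)C(C)=C | intermediate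
17 | (5R)-5-{(2E)-3-[(3E)-5-hydroxy-3-methylpent-3-en-1-yl]-2,4-dimethylpenta-2,4-dien-1-yl}-3,3-dimethyloxolan-2-ol (anomer mixture) | OC1O[C@H](C/C(C)=C(\CC/C(C)=C/CO)C(C)=C)CC1(C)C | intermediate
18 | (2RS,5R,7E)-8-[(3E)-5-hydroxy-3-methylpent-3-en-1-yl]-3,3,7,9-tetramethyl-1-nitrodeca-7,9-diene-2,5-diol | [O-][N+](=O)CC(O)C(C)(C)C[C@H](O)C/C(C)=C(\CC/C(C)=C/CO)C(C)=C | intermediate
19 | (2RS,5R,7E)-8-[(3E)-5-acetoxy-3-methylpent-3-en-1-yl]-3,3,7,9-tetramethyl-1-nitrodeca-7,9-diene-2,5-diyl diacetate | [O-][N+](=O)CC(OC(C)=O)C(C)(C)C[C@H](OC(C)=O)C/C(C)=C(\CC/C(C)=C/COC(C)=O)C(C)=C | intermediate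
20 | (1E,5S,7E)-8-[(3E)-5-acetoxy-3-methylpent-3-en-1-yl]-3,3,7,9-tetramethyl-1-nitrodeca-1,7,9-trien-5-yl acetate | [O-][N+](=O)/C=C/C(C)(C)C[C@H](OC(C)=O)C/C(C)=C(\CC/C(C)=C/COC(C)=O)C(C)=C | intermediate
21 | 6α-nitrolabda-8,13E-diene-2α,15-diyl diacetate (5α-H, 10β-CH3) | CC(=O)O[C@H]1CC(C)(C)[C@@H]2[C@@H]([N+](=O)[O-])CC(C)=C(CC/C(C)=C/COC(C)=O)[C@@]2(C)C1 | intermediate
22 | 6-oxolabda-8,13E-diene-2α,15-diyl diacetate | CC(=O)O[C@H]1CC(C)(C)[C@@H]2C(=O)CC(C)=C(CC/C(C)=C/COC(C)=O)[C@@]2(C)C1 | intermediate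
23 | 7α-hydroxy-6-oxolabda-8,13E-diene-2α,15-diyl diacetate (as potassium alkoxide in the flask) | CC(=O)O[C@H]1CC(C)(C)[C@@H]2C(=O)[C@@H](O)C(C)=C(CC/C(C)=C/COC(C)=O)[C@@]2(C)C1 | intermediate
24 | 6-oxolabda-8,13E-diene-2α,7α,15-triyl triacetate | CC(=O)O[C@H]1CC(C)(C)[C@@H]2C(=O)[C@@H](OC(C)=O)C(C)=C(CC/C(C)=C/COC(C)=O)[C@@]2(C)C1 | intermediate
25 | 6β-hydroxylabda-8,13E-diene-2α,7α,15-triyl triacetate | CC(=O)O[C@H]1CC(C)(C)[C@@H]2[C@H](O)[C@@H](OC(C)=O)C(C)=C(CC/C(C)=C/COC(C)=O)[C@@]2(C)C1 | intermediate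
26 | 6β-(3-methylbutanoyloxy)labda-8,13E-diene-2α,7α,15-triyl triacetate | CC(=O)O[C@H]1CC(C)(C)[C@@H]2[C@H](OC(=O)CC(C)C)[C@@H](OC(C)=O)C(C)=C(CC/C(C)=C/COC(C)=O)[C@@]2(C)C1 | intermediate
27 | 15-hydroxy-6β-(3-methylbutanoyloxy)labda-8,13E-diene-2α,7α-diyl diacetate (CNP0257091.1) | CC(=O)O[C@H]1CC(C)(C)[C@@H]2[C@H](OC(=O)CC(C)C)[C@@H](OC(C)=O)C(C)=C(CC/C(C)=C/CO)[C@@]2(C)C1 | target

**Step count**
Total: 16 steps. Longest linear sequence: 15 steps (steps 1–4 and 6–16); the chain fragment joins after one step (step 5).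

**Steps most likely to fail, and fallbacks**

Step 11 (cycloaddition). The C5–C10 bond joins a neopentyl carbon to a fully substituted diene terminus with an inside methyl, so the thermal reaction may be slow and ene or polymerisation paths may compete. Fallback: set out from lactol 17 and replace the nitroalkene by a Lewis‑acid‑activated enal. Wittig extension with Ph3P=CHCHO gives hydroxy enal F1, and Ac2O/pyridine gives enal diacetate F2. Me2AlCl‑promoted intramolecular Diels–Alder reaction at −40 °C (endo, same chair fold) gives 6α‑formyl decalin F3. Piperidine converts this into piperidine enamine F4, and CuCl/O2 cleavage of the enamine removes the extra carbon and comes back to the route at ketone 22.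

Step 12 (Nef). The C6 nitro group sits between C5 (flanked by two quaternary carbons) and C7, and its axial hydrogen is shielded, so nitronate formation or imine hydrolysis may stall at the oxime. Fallback: set out from nitro decalin 21 and go through the amine. Zn/AcOH reduction gives 6α‑amine F5. Condensation with 3,5‑di‑tert‑butyl‑1,2‑benzoquinone and prototropic shift gives aryl ketimine F6, and aqueous oxalic acid hydrolysis comes back to the route at ketone 22.

Step 15 (acylation). The 6β‑hydroxyl is axial and syn to two axial methyls, with the 7α‑acetate next to it, so acyl transfer to the neutral alcohol may be very slow. Fallback: set out from acetoxy ketone 24 and acylate the alkoxide as it is formed. LiBH(s‑Bu)3 in THF at −78 °C reduces C6 from the α face to give lithium 6β‑alkoxide F7, which is trapped in the same flask with 3‑methylbutanoyl chloride and comes back to the route at triester 26 (alcohol 25 is bypassed).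

**Further compounds**
F1 | step 11 | (2E,6S,8E)-6-hydroxy-9-[(3E)-5-hydroxy-3-methylpent-3-en-1-yl]-4,4,8,10-tetramethylundeca-2,8,10-trienal | O=C/C=C/C(C)(C)C[C@H](O)C/C(C)=C(\CC/C(C)=C/CO)C(C)=C
F2 | step 11 | (2E,6S,8E)-9-[(3E)-5-acetoxy-3-methylpent-3-en-1-yl]-4,4,8,10-tetramethyl-1-oxoundeca-2,8,10-trien-6-yl acetate | O=C/C=C/C(C)(C)C[C@H](OC(C)=O)C/C(C)=C(\CC/C(C)=C/COC(C)=O)C(C)=C
F3 | step 11 | 6α-formyllabda-8,13E-diene-2α,15-diyl diacetate | CC(=O)O[C@H]1CC(C)(C)[C@@H]2[C@@H](C=O)CC(C)=C(CC/C(C)=C/COC(C)=O)[C@@]2(C)C1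
F4 | step 11 | 6-(piperidin-1-ylmethylidene)labda-8,13E-diene-2α,15-diyl diacetate | CC(=O)O[C@H]1CC(C)(C)[C@@H]2C(=CN3CCCCC3)CC(C)=C(CC/C(C)=C/COC(C)=O)[C@@]2(C)C1
F5 | step 12 | 6α-aminolabda-8,13E-diene-2α,15-diyl diacetate | CC(=O)O[C@H]1CC(C)(C)[C@@H]2[C@@H](N)CC(C)=C(CC/C(C)=C/COC(C)=O)[C@@]2(C)C1
F6 | step 12 | 6-[(3,5-di-tert-butyl-2-hydroxyphenyl)imino]labda-8,13E-diene-2α,15-diyl diacetate | CC(=O)O[C@H]1CC(C)(C)[C@@H]2C(=Nc3cc(C(C)(C)C)cc(C(C)(C)C)c3O)CC(C)=C(CC/C(C)=C/COC(C)=O)[C@@]2(C)C1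
F7 | step 15 | lithium 2α,7α,15-triacetoxylabda-8,13E-dien-6β-olate | [Li+].CC(=O)O[C@H]1CC(C)(C)[C@@H]2[C@H]([O-])[C@@H](OC(C)=O)C(C)=C(CC/C(C)=C/COC(C)=O)[C@@]2(C)C1
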